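## Structural features

The target is a (2S)-flavanone in which benzene ring A is fused to dihydropyranone ring C, and ring C carries phenyl ring B at C2, the only stereocentre, so that only absolute control is at issue. Ring A is fully substituted: O1 at C8a, the carbonyl carbon on C4a, a hydroxyl at C5 hydrogen-bonded to C4=O, a methoxy group at C7, and two identical 2-hydroxy-5-(2-hydroxybenzyl)benzyl arms at C6 and C8. Each arm is an inner phenol ring D joined through CH2 to an outer phenol ring E. C2 is benzylic and β to the ketone, so base (and prolonged acid or heat) can open ring C by retro-oxa-Michael reaction to the 2'-hydroxychalcone and erase the configuration. The five phenols and four electron-rich diarylmethane units are sensitive to oxidants and to electrophiles such as formaldehyde equivalents. The real difficulty is twofold: joining both arms to ring A through carbon rather than oxygen, and introducing C2 late as a single enantiomer and keeping it. The key step exploits the mirror plane of ring A through C7 and C4a: C6 and C8 carry the same arm and O5 and O1 are equivalent while ring C is open, so ring C (C4, C3 and C2 with ring B) can be grafted between C4a and either oxygen of a symmetric 2-iodoresorcinol without a regiochemical question.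

## Logic of the disconnections

**21 to 20.** Only the four phenolic O–CH2OCH3 bonds on rings D and E are cut. The arm phenols must be masked while iodine, palladium and hydride are used, and acetals come off in mild acid, which ring C tolerates far better than base. Nothing is gained in skeleton, but every earlier intermediate becomes non-ionisable in the arms. The forward step must be mild enough to keep C2 and must trap the liberated formaldehyde equivalent.

**20 to 19.** The C2–H and C3–H bonds are removed, which deletes the stereocentre and leads to a flat, achiral flavone. The gain is that the stereocentre appears only after every C–C bond is in place. The forward step needs 1,4-selective hydride delivery to one face of C2 under catalyst control alone, no reduction of C4=O, and a non-basic medium.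

**19 to 14, 15 and 16.** The bonds C4a–C4, C4–C3 and O1–C2 are cut. This takes ring C apart into the one-carbon unit 15 and the two-carbon unit 16 (with ring B) and leaves ring A as a symmetric iodide. One ring and three bonds are thus made in one operation from two commercial pieces. The forward step requires CO insertion to outrun direct alkynylation, six-membered rather than five-membered closure, and tolerance of a crowded, electron-rich iodide with two free hydroxyls.

**14 to 13.** The C4a–I bond is cut. Iodine is the most fragile substituent and is best placed last; in 13 this carbon is the only C–H of ring A. No positional choice remains within ring A. Ring A must react much faster than rings D and E, which the free hydroxyls of ring A against the acetal-capped arms should secure.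

**13 to 11 (through 12).** A carboxyl group is restored on C4a (bond C4a–CO2CH3). It blocks the most nucleophilic carbon of ring A during benzylation and ties up both hydroxyls by chelation. This confines the arms to C6 and C8. The forward step must hydrolyse a hindered, chelated ester and expel CO2 without touching the acetals.

**11 to 10 and two molecules of 8.** The two ring A–CH2 bonds (C6–CH2 and C8–CH2) are cut. The cut follows the symmetry, so one arm synthesis serves twice. The molecule falls into a small ring A ester and the arm electrophile. The forward step must alkylate at carbon, not oxygen, and do so twice.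

**10 to 9.** The O–CH3 bond of the future C7 methoxy group is cut, leading to commercial 9. The forward step must methylate only the one hydroxyl that is not chelated to the ester.

**8 to 7, and 7 to 2 and 5 (through 6).** The C–Br bond is first exchanged for C–OH. The bond between C5 of ring D and the methylene of ring E is then cut. It is the only bond joining the two arm rings, and the bromine position in 2 fixes its regiochemistry. Two monocyclic pieces result. The forward step is an sp2–sp3 cross-coupling that must tolerate a free benzylic alcohol and two acetals.

**2 to 1; 5 to 4 to 3.** Only O–CH2OCH3 and C–Br bonds are cut, leading to commercial 1 and 3. The forward steps must protect the phenol in the presence of the benzylic alcohol and brominate without acid.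

## Other disconnections considered

Alternative 1: The cut is at the two aryl–CH2 bonds between C5 of each ring D and the methylene of each ring E, so both outer rings arrive last.
- **Forward step:** The (2S)-flavanone with two 5-bromo-2-(methoxymethoxy)benzyl arms (A1) would be electrolysed with two equivalents of the N-hydroxyphthalimide ester of 2-(methoxymethoxy)phenylacetic acid (A2), NiBr2(dme) and 4,4'-di-tert-butyl-2,2'-bipyridine. Low-valent nickel formed at the cathode adds to each C–Br bond. A2 takes up an electron and fragments to CO2, phthalimide anion and a 2-(methoxymethoxy)benzyl radical. Radical capture and reductive elimination should give the tetrakis(methoxymethyl) ether A3, which is the same compound as 20.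
- **In its favour:** It is the most convergent plan. The arm shrinks to a bromosalicyl unit, the outer ring comes from a stable acid derivative, and only the final deprotection would follow.
- **Against it here:** The coupling must succeed twice on one molecule, so hydrodebromination or single coupling would give by-products that are hard to separate. The stabilised benzylic radical would tend to dimerise. Most seriously, the reaction runs on the finished flavanone: its aryl ketone can accept electrons, C2 can be lost by base-induced ring opening near the cathode, and the free chelated 5-hydroxyl is a proton source for protodehalogenation.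
- **Comparison:** On structure both plans reach the same penultimate compound. On convergence and on the length of the arm synthesis alternative 1 is the better plan. On mechanism the chosen plan is safer, because C2 is created after all C–C bonds and then meets only a neutral reduction and mild acid. On step economy the two are about equal, since A1 still needs its own ring A, ring C and asymmetric step.

Alternative 2: The cut is the C2–C3 bond; C2 and ring B come from an O-benzyl group on ring A.
- **Forward step:** The α-diazoketone A4 (the 2,6-bis(benzyloxy)aryl diazomethyl ketone with both protected arms) would be decomposed by a chiral dirhodium tetracarboxylate such as Rh2(DOSP)4 or Rh2(PTTL)4, each in the antipode that leads to the 2S product. The rhodium carbenoid at C3 inserts into a benzylic C–H bond of one of the two equivalent O-benzyl groups, which would close ring C and set C2 in the 5-O-benzyl flavanone A5.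
- **In its favour:** Ring closure and stereocentre formation are one event, so no separate asymmetric reduction is needed; on this point it is better than the chosen plan. It uses the same ring A symmetry (either benzyl group may react; the other protects O5). C4 comes from a benzoic acid, so no pressurised CO is needed; on that point it is equal or better.
- **Against it here:** An acceptor-only carbenoid next to an ether oxygen is prone to oxonium ylide formation and 1,2-benzyl shift, which would close a five-membered ring instead. Six-membered insertion is generally less favoured than five-membered. Asymmetric induction with such carbenoids is usually modest. The hindered 2,6-disubstituted acid must be activated and treated with diazomethane in the presence of acid-labile acetals. The 5-O-benzyl group must later be removed by hydrogenolysis beside the benzylic C2–O1 bond.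
- **Comparison:** On structure both plans use the same symmetric ring A. On mechanism the alternative is the more elegant but the less predictable in chemoselectivity and in enantiomeric purity, whereas the chosen annulation is an established reaction type and the later reduction has only one reactive site. On step economy the alternative could be one step shorter after ring closure but pays for it with the diazoketone preparation, so the two are about equal.

Alternative 3: Three bonds of ring A are cut (C8a–C8, C7–C6 and C8a–C4a), so the hexasubstituted ring is built rather than decorated.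
- **Forward step:** The 3-methoxy-2-(arylmethyl)cyclobutenone A6 and the 1-methoxy-3-arylpropyne A7 would be heated in toluene. Four-electron opening gives a vinylketene, regioselective [2+2] addition to the electron-rich alkyne follows, then a second four-electron opening, six-electron closure and tautomerisation should give the phenol A8.
- **In its favour:** Each substituent is placed by the connectivity of the two fragments, so no C- versus O-alkylation question arises; on this point it is better than the chosen plan, whose weakest preparatory step is exactly that benzylation. The conditions are neutral and thermal and should spare the acetals.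
- **Against it here:** A8 still has hydrogen at C4a and a methyl ether at O5. Ring C, ring B, the stereocentre and a regioselective 5-O-demethylation beside the 7-methoxy group all remain to be done, the C4a acylation most likely under acidic conditions. A6 and A7 each need several steps, and ynol ethers are sensitive. The ring A symmetry is not used, so two different arm-bearing fragments must be made.
- **Comparison:** On structure the alternative solves ring A but nothing else. On mechanism it is reliable in regiochemistry and is the equal of the chosen plan in tolerance of protecting groups. On step economy it is clearly longer.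

Key step: step 10

Remarks and assumptions:
- The target is taken to be the 7-O-methyl ether with free 5-hydroxyl and 2S configuration, as its SMILES string in the compound list shows. The connectivity of 14 and 19 was compared atom by atom with it (arm joined through C1 of ring D, outer ring on C5 of ring D) and is consistent with it.
- Compound 1 is taken to be a catalogue compound and is used as bought.
- Precursor 14 is kept as the free, symmetric diol: a free ortho hydroxyl is needed for ring closure, and protecting one would destroy the symmetry. The arms stay as methoxymethyl ethers because these make the iodination ring-A-selective. Iodine is introduced last, at the only C–H of ring A after the carboxyl group has left, and 14 is used at once, protected from light.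
- The sense of induction of the copper hydride catalyst in step 11 is not taken as known. The ligand antipode is to be fixed by a test reduction of a simple flavone; (S) is written for definiteness.
- Abbreviation: ArCH2 = {2-(methoxymethoxy)-5-[2-(methoxymethoxy)benzyl]phenyl}methyl, the protected arm.

## Route

Step 1
Reactants: 1 5-bromo-2-hydroxybenzyl alcohol
Product: 2 [5-bromo-2-(methoxymethoxy)phenyl]methanol
Conditions: MOMCl (1.1 equiv), K2CO3, acetone, 0 °C to rt
Reagents that add atoms: chloromethyl methyl ether, COCCl
Why: Williamson-type O-alkylation; carbonate ionises only the phenol, so the phenoxide is methoxymethylated and the benzylic alcohol stays free.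

Step 2
Reactants: 3 2-hydroxybenzyl alcohol
Product: 4 [2-(methoxymethoxy)phenyl]methanol
Conditions: MOMCl (1.1 equiv), K2CO3, acetone, 0 °C to rt
Reagents that add atoms: chloromethyl methyl ether, COCCl
Why: Same phenol-selective O-alkylation as in step 1.

Step 3
Reactants: 4 [2-(methoxymethoxy)phenyl]methanol
Product: 5 1-(bromomethyl)-2-(methoxymethoxy)benzene
Conditions: CBr4, PPh3, CH2Cl2, 0 °C
Reagents that add atoms: carbon tetrabromide, BrC(Br)(Br)Br
Why: Appel reaction of a primary benzylic alcohol; the neutral conditions should spare the acid-labile acetal.

Step 4
Reactants: 2 [5-bromo-2-(methoxymethoxy)phenyl]methanol; 5 1-(bromomethyl)-2-(methoxymethoxy)benzene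
Product: 7 {2-(methoxymethoxy)-5-[2-(methoxymethoxy)benzyl]phenyl}methanol (arm alcohol), via pinacol boronate 6 (not isolated)
Conditions: B2pin2 (1.05 equiv), PdCl2(dppf) (3 mol %), KOAc, 1,4-dioxane, 90 °C; then 5, aq. K3PO4, 70 °C
Reagents that add atoms: bis(pinacolato)diboron, CC1(C)OB(OC1(C)C)B1OC(C)(C)C(C)(C)O1 (its boryl group is present only in intermediate 6)
Why: Miyaura borylation of the aryl bromide, then Suzuki–Miyaura coupling of the arylboronate with the benzylic bromide in the same flask, forms the sp2–sp3 bond at C5 of ring D; the free alcohol and both acetals are compatible with these weakly basic conditions.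

Step 5
Reactants: 7 {2-(methoxymethoxy)-5-[2-(methoxymethoxy)benzyl]phenyl}methanol
Product: 8 2-(bromomethyl)-1-(methoxymethoxy)-4-[2-(methoxymethoxy)benzyl]benzene (arm bromide, ArCH2Br)
Conditions: CBr4, PPh3, CH2Cl2, 0 °C; used without storage
Reagents that add atoms: carbon tetrabromide, BrC(Br)(Br)Br
Why: Appel reaction as in step 3; the ortho-alkoxybenzyl bromide is reactive and is therefore carried on directly.

Step 6
Reactants: 9 methyl 2,4,6-trihydroxybenzoate
Product: 10 methyl 2,6-dihydroxy-4-methoxybenzoate
Conditions: MeI (1.0 equiv), K2CO3 (1.0 equiv), acetone, rt
Reagents that add atoms: iodomethane, CI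
Why: O-methylation; the 4-hydroxyl is the most acidic and the only one not chelated to the ester, so one equivalent of base and iodomethane should methylate it selectively.

Step 7
Reactants: 10 methyl 2,6-dihydroxy-4-methoxybenzoate; 8 arm bromide ArCH2Br (2.1 equiv)
Product: 11 methyl 3,5-bis(ArCH2)-2,6-dihydroxy-4-methoxybenzoate
Conditions: LiOtBu (2.1 equiv), toluene, 0 to 70 °C
Reagents that add atoms: none
Why: C-alkylation of an ambident phenoxide with a soft benzylic bromide: C3 and C5 are the only open ring carbons and each is ortho or para to a phenoxide oxygen. The lithium ion held between phenoxide and ester oxygen in non-polar toluene should shield oxygen and steer the bromide to carbon; each alkylation is followed by rearomatisation.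

Step 8
Reactants: 11 methyl 3,5-bis(ArCH2)-2,6-dihydroxy-4-methoxybenzoate
Product: 13 4,6-bis(ArCH2)-5-methoxybenzene-1,3-diol, via carboxylic acid 12 (not isolated)
Conditions: KOH, 1,4-dioxane/H2O, 100 °C, Ar; then AcOH to pH 6, 80 °C
Reagents that add atoms: none
Why: Saponification of the hindered salicylate, then protodecarboxylation of the 2,6-dihydroxybenzoic acid by ipso-protonation of the electron-rich ring, the classical removal of a carboxyl blocking group from a phloroglucinol nucleus. Acetals and the methyl ether should survive base and pH 6.

Step 9
Reactants: 13 4,6-bis(ArCH2)-5-methoxybenzene-1,3-diol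
Product: 14 4,6-bis(ArCH2)-2-iodo-5-methoxybenzene-1,3-diol
Conditions: I2 (1.05 equiv), NaHCO3, THF/H2O, 0 °C, dark; Na2S2O3 work-up
Reagents that add atoms: iodine, II
Why: Electrophilic aromatic iodination at the single C–H of ring A, which lies between two hydroxyls, the position at which resorcinol itself is iodinated under these conditions. The acetal-capped rings D and E are much less nucleophilic and should not react with iodine alone.

Step 10
Reactants: 14 4,6-bis(ArCH2)-2-iodo-5-methoxybenzene-1,3-diol; 15 carbon monoxide; 16 phenylacetylene (2 equiv)
Product: 19 6,8-bis(ArCH2)-5-hydroxy-7-methoxy-2-phenyl-4H-chromen-4-one (flavone), via aryl ynone 17 (not isolated), via enaminone 18 (not isolated)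
Conditions: PdCl2(PPh3)2 (5 mol %), CO (20 bar), Et2NH, 110 °C, no copper salt
Reagents that add atoms: diethylamine, CCNCC (its atoms are present only in intermediate 18 and leave again on ring closure)
Why: The divalent precatalyst PdCl2(PPh3)2 is reduced in the flask to zerovalent palladium, which adds to the C4a–I bond of 14; CO insertion gives the aroylpalladium species, and amine-assisted transfer of the acetylide with reductive elimination gives ynone 17 (C4a–C4 and C4–C3). Diethylamine adds to 17 to give enaminone 18, and an ortho hydroxyl then attacks the β-carbon with loss of diethylamine (O1–C2). Ring C therefore closes in the 6-endo mode, formally 6-endo-dig on the ynone and in practice a 6-endo-trig addition–elimination on the enaminone. The closest known reaction type is the palladium/diethylamine carbonylative annulation of 2-iodophenols with terminal alkynes to flavones. No stereocentre is formed. CO insertion must outrun direct alkynylation, which would lead to furan closure; CO pressure, the electron-rich aryl–palladium bond and the absence of copper should secure this. Pyranone rather than five-membered closure is needed and is steered by the secondary-amine relay. Which hydroxyl closes is immaterial because 14 has a mirror plane through C–I and C–OCH3; the other hydroxyl becomes the chelated 5-hydroxyl.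

Step 11
Reactants: 19 6,8-bis(ArCH2)-5-hydroxy-7-methoxy-2-phenyl-4H-chromen-4-one
Product: 20 (2S)-6,8-bis(ArCH2)-5-hydroxy-7-methoxy-2-phenylchroman-4-one
Conditions: Cu(OAc)2·H2O (5 mol %), (S)-DTBM-SEGPHOS (5.5 mol %), (EtO)2MeSiH (4 equiv), t-BuOH (3 equiv), toluene, 0 °C to rt; then NH4F, MeOH
Reagents that add atoms: none
Why: Copper hydride-catalysed asymmetric conjugate reduction, a reaction type known for chromones: the ligated CuH delivers hydride to C2 of the vinylogous ester and t-BuOH protonates the copper enolate at C3. The chiral bisphosphine alone selects the face of C2 and so sets the 2S centre. The medium is neutral, so ring C should not open, and any silyl ether formed at O5 is cleaved in the fluoride work-up.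

Step 12
Reactants: 20 (2S)-6,8-bis(ArCH2)-5-hydroxy-7-methoxy-2-phenylchroman-4-one
Product: 21 (2S)-5-hydroxy-6,8-bis[2-hydroxy-5-(2-hydroxybenzyl)benzyl]-7-methoxy-2-phenylchroman-4-one (target)
Conditions: HCl (1.25 M in MeOH), THF, 40 °C
Reagents that add atoms: none
Why: Acid-catalysed acetal exchange removes the four methoxymethyl groups, with methanol trapping the formaldehyde unit as its dimethyl acetal. Mild acid at 40 °C should not open ring C, so C2 is expected to keep its configuration; the aryl methyl ether is inert.

## Compound list

1 | 5-bromo-2-hydroxybenzyl alcohol | OCc1cc(Br)ccc1O | starting material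
2 | [5-bromo-2-(methoxymethoxy)phenyl]methanol | COCOc1ccc(Br)cc1CO | intermediate
3 | 2-hydroxybenzyl alcohol | OCc1ccccc1O | starting material
4 | [2-(methoxymethoxy)phenyl]methanol | COCOc1ccccc1CO | intermediate
5 | 1-(bromomethyl)-2-(methoxymethoxy)benzene | COCOc1ccccc1CBr | intermediate
6 | [2-(methoxymethoxy)-5-(4,4,5,5-tetramethyl-1,3,2-dioxaborolan-2-yl)phenyl]methanol | COCOc1ccc(B2OC(C)(C)C(C)(C)O2)cc1CO | intermediate (not isolated)
7 | {2-(methoxymethoxy)-5-[2-(methoxymethoxy)benzyl]phenyl}methanol (arm alcohol) | COCOc1ccc(Cc2ccccc2OCOC)cc1CO | intermediate
8 | 2-(bromomethyl)-1-(methoxymethoxy)-4-[2-(methoxymethoxy)benzyl]benzene (arm bromide, ArCH2Br) | COCOc1ccc(Cc2ccccc2OCOC)cc1CBr | intermediate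
9 | methyl 2,4,6-trihydroxybenzoate | COC(=O)c1c(O)cc(O)cc1O | starting material
10 | methyl 2,6-dihydroxy-4-methoxybenzoate | COC(=O)c1c(O)cc(OC)cc1O | intermediate
11 | methyl 3,5-bis(ArCH2)-2,6-dihydroxy-4-methoxybenzoate | COC(=O)c1c(O)c(Cc2cc(Cc3ccccc3OCOC)ccc2OCOC)c(OC)c(Cc2cc(Cc3ccccc3OCOC)ccc2OCOC)c1O | intermediate
12 | 3,5-bis(ArCH2)-2,6-dihydroxy-4-methoxybenzoic acid | OC(=O)c1c(O)c(Cc2cc(Cc3ccccc3OCOC)ccc2OCOC)c(OC)c(Cc2cc(Cc3ccccc3OCOC)ccc2OCOC)c1O | intermediate (not isolated)
13 | 4,6-bis(ArCH2)-5-methoxybenzene-1,3-diol | COc1c(Cc2cc(Cc3ccccc3OCOC)ccc2OCOC)c(O)cc(O)c1Cc1cc(Cc3ccccc3OCOC)ccc1OCOC | intermediate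
14 | 4,6-bis(ArCH2)-2-iodo-5-methoxybenzene-1,3-diol | COc1c(Cc2cc(Cc3ccccc3OCOC)ccc2OCOC)c(O)c(I)c(O)c1Cc1cc(Cc3ccccc3OCOC)ccc1OCOC | intermediate
15 | carbon monoxide | [C-]#[O+] | starting material
16 | phenylacetylene | C#Cc1ccccc1 | starting material
17 | 1-[3,5-bis(ArCH2)-2,6-dihydroxy-4-methoxyphenyl]-3-phenylprop-2-yn-1-one | COc1c(Cc2cc(Cc3ccccc3OCOC)ccc2OCOC)c(O)c(C(=O)C#Cc2ccccc2)c(O)c1Cc1cc(Cc3ccccc3OCOC)ccc1OCOC | intermediate (not isolated)
18 | (E)-1-[3,5-bis(ArCH2)-2,6-dihydroxy-4-methoxyphenyl]-3-(diethylamino)-3-phenylprop-2-en-1-one | COc1c(Cc2cc(Cc3ccccc3OCOC)ccc2OCOC)c(O)c(C(=O)/C=C(/N(CC)CC)c2ccccc2)c(O)c1Cc1cc(Cc3ccccc3OCOC)ccc1OCOC | intermediate (not isolated)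
19 | 6,8-bis(ArCH2)-5-hydroxy-7-methoxy-2-phenyl-4H-chromen-4-one | COc1c(Cc2cc(Cc3ccccc3OCOC)ccc2OCOC)c(O)c2c(c1Cc1cc(Cc3ccccc3OCOC)ccc1OCOC)oc(-c1ccccc1)cc2=O | intermediate
20 | (2S)-6,8-bis(ArCH2)-5-hydroxy-7-methoxy-2-phenylchroman-4-one | COc1c(Cc2cc(Cc3ccccc3OCOC)ccc2OCOC)c(O)c2c(c1Cc1cc(Cc3ccccc3OCOC)ccc1OCOC)O[C@H](c1ccccc1)CC2=O | intermediate
21 | (2S)-5-hydroxy-6,8-bis[2-hydroxy-5-(2-hydroxybenzyl)benzyl]-7-methoxy-2-phenylchroman-4-one | COc1c(Cc2cc(Cc3ccccc3O)ccc2O)c(O)c2c(c1Cc1cc(Cc3ccccc3O)ccc1O)O[C@H](c1ccccc1)CC2=O | target

## Step count and least certain steps

Total step count: 12. Longest linear sequence: 10 steps (steps 2, 3, 4, 5, 7, 8, 9, 10, 11 and 12, from 3 to 21).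

**Step 10 (key step).** The most likely failures are loss of iodine by reduction before CO insertion, direct alkynylation without CO followed by furan closure, and capture of the aroylpalladium species by diethylamine. All stem from a crowded, very electron-rich iodide whose palladium intermediates are slow to move on. The fallback sets out from 13 and comes back at 19. 13 is heated with ethyl benzoylacetate without catalyst (diphenyl ether, about 240 °C, argon), the thermal pyrone synthesis known for phloroglucinols. C-acylation at the only open carbon of ring A and cyclodehydration onto either hydroxyl would build C4, C3 and C2 from the keto ester instead of CO and alkyne. No new isolated compound arises.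

**Step 7.** O-benzylation, stopping after one arm, or a third alkylation with loss of aromaticity may compete, because the phenoxide is ambident and the second alkylation is more hindered. The fallback sets out from 10 and 8 and comes back at 11. 10 is brominated at both open positions with N-bromosuccinimide (2 equiv, MeCN, 0 °C) to methyl 3,5-dibromo-2,6-dihydroxy-4-methoxybenzoate F1. 8 is converted with zinc dust and LiCl in THF into {2-(methoxymethoxy)-5-[2-(methoxymethoxy)benzyl]benzyl}zinc bromide F2. A double Negishi coupling (Pd(OAc)2, SPhos, THF, rt to 50 °C, F2 added slowly in excess) then forms both ring A–CH2 bonds at carbon by construction.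

**Step 11.** Conversion may be slow because the chelated, doubly flanked vinylogous ester is a poor acceptor, and face selection on a 2-aryl substrate may be incomplete. The fallback sets out from 19 and comes back at 20. Hydrogenation with [Ru(cod)(2-methylallyl)2] and a chiral N-heterocyclic carbene (from SINpEt·HBF4 and KOtBu) under H2 pressure in toluene reduces C2=C3 enantioselectively and is allowed to run on to the (2S,4S)-6,8-bis(ArCH2)-7-methoxy-2-phenylchroman-4,5-diol F3. Activated MnO2 in CH2Cl2 then reoxidises the benzylic C4 alcohol to the ketone.

**Step 12.** Partial racemisation by acid-promoted opening and reclosure of ring C is possible, as is attack of the liberated methoxymethyl cation on the freed phenol rings; both grow with time and temperature. The fallback sets out from 19 and comes back at 21, and moves the acid step to a stage without a stereocentre. The acetals are removed from the flavone (HCl in MeOH, 60 °C) to give 5-hydroxy-6,8-bis[2-hydroxy-5-(2-hydroxybenzyl)benzyl]-7-methoxy-2-phenyl-4H-chromen-4-one F4. The four arm phenols are then silylated (TBSCl, imidazole, DMF; the chelated 5-hydroxyl stays free) to the tetrakis(tert-butyldimethylsilyl) ether of the flavone F5. The conditions of step 11 should give the corresponding (2S)-flavanone tetrakis(tert-butyldimethylsilyl) ether F6. Buffered fluoride (TBAF/AcOH 1:1, THF, 0 °C) finally releases 21 without acid or free base.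

## Further compounds

F1 | step 7 | methyl 3,5-dibromo-2,6-dihydroxy-4-methoxybenzoate | COC(=O)c1c(O)c(Br)c(OC)c(Br)c1O
F2 | step 7 | {2-(methoxymethoxy)-5-[2-(methoxymethoxy)benzyl]benzyl}zinc bromide | COCOc1ccc(Cc2ccccc2OCOC)cc1C[Zn]Br
F0 | step 10 | none | none
F3 | step 11 | (2S,4S)-6,8-bis(ArCH2)-7-methoxy-2-phenylchroman-4,5-diol | COc1c(Cc2cc(Cc3ccccc3OCOC)ccc2OCOC)c(O)c2c(c1Cc1cc(Cc3ccccc3OCOC)ccc1OCOC)O[C@H](c1ccccc1)C[C@@H]2O
F4 | step 12 | 5-hydroxy-6,8-bis[2-hydroxy-5-(2-hydroxybenzyl)benzyl]-7-methoxy-2-phenyl-4H-chromen-4-one | COc1c(Cc2cc(Cc3ccccc3O)ccc2O)c(O)c2c(c1Cc1cc(Cc3ccccc3O)ccc1O)oc(-c1ccccc1)cc2=O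
F5 | step 12 | 5-hydroxy-7-methoxy-2-phenyl-6,8-bis{2-(tert-butyldimethylsilyloxy)-5-[2-(tert-butyldimethylsilyloxy)benzyl]benzyl}-4H-chromen-4-one | COc1c(Cc2cc(Cc3ccccc3O[Si](C)(C)C(C)(C)C)ccc2O[Si](C)(C)C(C)(C)C)c(O)c2c(c1Cc1cc(Cc3ccccc3O[Si](C)(C)C(C)(C)C)ccc1O[Si](C)(C)C(C)(C)C)oc(-c1ccccc1)cc2=O
F6 | step 12 | (2S)-5-hydroxy-7-methoxy-2-phenyl-6,8-bis{2-(tert-butyldimethylsilyloxy)-5-[2-(tert-butyldimethylsilyloxy)benzyl]benzyl}chroman-4-one | COc1c(Cc2cc(Cc3ccccc3O[Si](C)(C)C(C)(C)C)ccc2O[Si](C)(C)C(C)(C)C)c(O)c2c(c1Cc1cc(Cc3ccccc3O[Si](C)(C)C(C)(C)C)ccc1O[Si](C)(C)C(C)(C)C)O[C@H](c1ccccc1)CC2=O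
A1 | alternative 1 | (2S)-6,8-bis[5-bromo-2-(methoxymethoxy)benzyl]-5-hydroxy-7-methoxy-2-phenylchroman-4-one | COc1c(Cc2cc(Br)ccc2OCOC)c(O)c2c(c1Cc1cc(Br)ccc1OCOC)O[C@H](c1ccccc1)CC2=O
A2 | alternative 1 | 1,3-dioxoisoindolin-2-yl 2-[2-(methoxymethoxy)phenyl]acetate | COCOc1ccccc1CC(=O)ON1C(=O)c2ccccc2C1=O
A3 | alternative 1 | (2S)-6,8-bis(ArCH2)-5-hydroxy-7-methoxy-2-phenylchroman-4-one (identical with 20) | COc1c(Cc2cc(Cc3ccccc3OCOC)ccc2OCOC)c(O)c2c(c1Cc1cc(Cc3ccccc3OCOC)ccc1OCOC)O[C@H](c1ccccc1)CC2=O
A4 | alternative 2 | 1-[2,6-bis(benzyloxy)-3,5-bis(ArCH2)-4-methoxyphenyl]-2-diazoethan-1-one | COc1c(Cc2cc(Cc3ccccc3OCOC)ccc2OCOC)c(OCc2ccccc2)c(C(=O)C=[N+]=[N-])c(OCc2ccccc2)c1Cc1cc(Cc3ccccc3OCOC)ccc1OCOC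
A5 | alternative 2 | (2S)-5-(benzyloxy)-6,8-bis(ArCH2)-7-methoxy-2-phenylchroman-4-one | COc1c(Cc2cc(Cc3ccccc3OCOC)ccc2OCOC)c(OCc2ccccc2)c2c(c1Cc1cc(Cc3ccccc3OCOC)ccc1OCOC)O[C@H](c1ccccc1)CC2=O
A6 | alternative 3 | 2-(ArCH2)-3-methoxycyclobut-2-en-1-one | COC1=C(Cc2cc(Cc3ccccc3OCOC)ccc2OCOC)C(=O)C1
A7 | alternative 3 | 2-(3-methoxyprop-2-yn-1-yl)-1-(methoxymethoxy)-4-[2-(methoxymethoxy)benzyl]benzene | COC#CCc1cc(Cc2ccccc2OCOC)ccc1OCOC
A8 | alternative 3 | 2,4-bis(ArCH2)-3,5-dimethoxyphenol | COc1cc(O)c(Cc2cc(Cc3ccccc3OCOC)ccc2OCOC)c(OC)c1Cc1cc(Cc3ccccc3OCOC)ccc1OCOC
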